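The C4a–C5 bond of ring A is the disconnection. The oxygen-bearing carbons C5–C8 of ring A are C1–C4 of a β-D-glucopyranoside whose aglycon oxygen is O7' of the bromochromone, and C8a/C4a are sugar C5/C6. A Lewis-acid-triggered Ferrier-type carbocyclization that keeps the aglycon converts the aryl 6-deoxyhex-5-enopyranoside into the aryloxy cyclohexanone in one operation. It forms C4a–C5, closes ring A, preserves the C5–O–C7' ether with its β configuration, and leaves the C8a ketone for pyranone annulation. The precursor is 6-bromo-2-(2-phenylethyl)chromon-7-yl 2,4-di-O-benzyl-3-O-(4-methoxybenzyl)-6-deoxy-β-D-xylo-hex-5-enopyranoside; its O3 (later O7) is released afterwards for the dioxepine closure onto C6'.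

Key step: step 12

Remark: unprimed locants (ring A = C4a, C5, C6, C7, C8, C8a) refer to the tetrahydrochromone half and primed locants to the aromatic chromone half; commercial diacetone-D-glucose 7, the bis-acetonide of D-glucose, is taken as the chiral-pool source.

Step 1
Reactants: 1 1-(5-bromo-2,4-dihydroxyphenyl)ethanone; 2 ethyl 3-phenylpropanoate
Product: 4 6-bromo-7-hydroxy-2-(2-phenylethyl)-4H-chromen-4-one, via β-diketone 3 (not isolated)
Conditions: LiN(SiMe3)2 (5 equiv), THF, −78 °C to 50 °C; aq. HCl; then H2SO4 (cat.), AcOH, 100 °C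
Reagents that add atoms: none
Why: Claisen condensation of the lithium enolate of the bis-phenoxide of 1 with ester 2 should give β-diketone 3, and acid-catalysed cyclodehydration through the ortho-hydroxyl (the classical chromone synthesis from 2-hydroxyacetophenones) closes the pyranone while the bromine and the para-hydroxyl stay untouched.

Step 2
Reactants: 5 2,2,6-trimethyl-4H-1,3-dioxin-4-one
Product: 6 6-[2-(4-methoxyphenyl)ethyl]-2,2-dimethyl-4H-1,3-dioxin-4-one
Conditions: LiN(iPr)2 (1.1 equiv), THF/DMPU, −78 °C; 4-methoxybenzyl bromide, −78 to −20 °C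
Reagents that add atoms: 4-methoxybenzyl bromide, COc1ccc(CBr)cc1
Why: Deprotonation of the 6-methyl group gives the lithium dienolate, which a reactive benzylic bromide alkylates at the exocyclic γ-carbon (vinylogous enolate alkylation), installing the 4-methoxyphenethyl chain destined for C2 of the ring A pyranone.

Step 3
Reactants: 7 1,2:5,6-di-O-isopropylidene-α-D-glucofuranose
Product: 8 1,2:5,6-di-O-isopropylidene-3-O-(4-methoxybenzyl)-α-D-glucofuranose
Conditions: NaH, 4-methoxybenzyl chloride, Bu4NI (cat.), DMF, 0 °C to rt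
Reagents that add atoms: 4-methoxybenzyl chloride, COc1ccc(CCl)cc1
Why: Williamson etherification of the only free hydroxyl, O3, which later becomes O7 of ring A and must be unmasked independently of the benzyl ethers.

Step 4
Reactants: 8 1,2:5,6-di-O-isopropylidene-3-O-(4-methoxybenzyl)-α-D-glucofuranose
Product: 9 3-O-(4-methoxybenzyl)-D-glucopyranose (anomeric mixture)
Conditions: Amberlite IR-120 (H+ form), H2O/1,4-dioxane, 70 °C
Reagents that add atoms: none
Why: Acid-catalysed hydrolysis of both isopropylidene ketals, which are much more labile than the benzylic PMB ether under dilute aqueous sulfonic-acid conditions, lets the sugar relax to the pyranose hemiacetal.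

Step 5
Reactants: 9 3-O-(4-methoxybenzyl)-D-glucopyranose
Product: 10 1,2,4,6-tetra-O-acetyl-3-O-(4-methoxybenzyl)-D-glucopyranose (anomeric mixture)
Conditions: Ac2O, pyridine, DMAP (cat.), 0 °C to rt
Reagents that add atoms: acetic anhydride, CC(=O)OC(C)=O
Why: Exhaustive DMAP-catalysed acetylation, which places at O2 the participating ester needed for the glycosylation.

Step 6
Reactants: 10 1,2,4,6-tetra-O-acetyl-3-O-(4-methoxybenzyl)-D-glucopyranose
Product: 11 2,4,6-tri-O-acetyl-3-O-(4-methoxybenzyl)-D-glucopyranose (anomeric mixture)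
Conditions: H2NNH2·AcOH, DMF, rt
Reagents that add atoms: none
Why: Hydrazinolysis should remove only the anomeric acetate, the most electrophilic ester because its leaving group is a hemiacetal oxygen.

Step 7
Reactants: 11 2,4,6-tri-O-acetyl-3-O-(4-methoxybenzyl)-D-glucopyranose
Product: 12 2,4,6-tri-O-acetyl-3-O-(4-methoxybenzyl)-D-glucopyranosyl N-phenyl-2,2,2-trifluoroacetimidate (anomeric mixture)
Conditions: CF3C(=NPh)Cl, K2CO3, acetone, rt
Reagents that add atoms: 2,2,2-trifluoro-N-phenylacetimidoyl chloride, FC(F)(F)C(Cl)=Nc1ccccc1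
Why: Base-mediated O-imidoylation of the hemiacetal gives an N-aryl trifluoroacetimidate donor, a leaving group well suited to weakly nucleophilic phenols because it resists rearrangement to an unreactive amide.

Step 8
Reactants: 12 2,4,6-tri-O-acetyl-3-O-(4-methoxybenzyl)-D-glucopyranosyl N-phenyl-2,2,2-trifluoroacetimidate; 4 6-bromo-7-hydroxy-2-(2-phenylethyl)-4H-chromen-4-one
Product: 13 6-bromo-4-oxo-2-(2-phenylethyl)-4H-chromen-7-yl 2,4,6-tri-O-acetyl-3-O-(4-methoxybenzyl)-β-D-glucopyranoside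
Conditions: BF3·OEt2 (0.2 equiv), 4 Å MS, CH2Cl2, −20 °C to rt
Reagents that add atoms: none
Why: Lewis-acid-activated imidate glycosylation of the phenol, in which neighbouring-group participation by the 2-O-acetyl group blocks the α face so that the phenol enters trans to O2 and sets the β (1,2-trans) anomeric configuration that becomes C5 of ring A.

Step 9
Reactants: 13 6-bromo-4-oxo-2-(2-phenylethyl)-4H-chromen-7-yl 2,4,6-tri-O-acetyl-3-O-(4-methoxybenzyl)-β-D-glucopyranoside
Product: 14 6-bromo-4-oxo-2-(2-phenylethyl)-4H-chromen-7-yl 3-O-(4-methoxybenzyl)-β-D-glucopyranoside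
Conditions: NaOMe (0.1 equiv), MeOH/THF, 0 °C; AcOH quench
Reagents that add atoms: none
Why: Zemplén transesterification with catalytic methoxide at 0 °C should remove the three acetates without opening the chromone or cleaving the aryl glycoside.

Step 10
Reactants: 14 6-bromo-4-oxo-2-(2-phenylethyl)-4H-chromen-7-yl 3-O-(4-methoxybenzyl)-β-D-glucopyranoside
Product: 15 6-bromo-4-oxo-2-(2-phenylethyl)-4H-chromen-7-yl 6-deoxy-6-iodo-3-O-(4-methoxybenzyl)-β-D-glucopyranoside
Conditions: I2, PPh3, imidazole, THF, rt to 50 °C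
Reagents that add atoms: iodine, II
Why: Garegg–Samuelsson (Appel-type) iodination is selective for the primary 6-hydroxyl, because SN2 displacement at the two hindered secondary carbinols is far slower.

Step 11
Reactants: 15 6-bromo-4-oxo-2-(2-phenylethyl)-4H-chromen-7-yl 6-deoxy-6-iodo-3-O-(4-methoxybenzyl)-β-D-glucopyranoside
Product: 17 6-bromo-4-oxo-2-(2-phenylethyl)-4H-chromen-7-yl 2,4-di-O-benzyl-6-deoxy-3-O-(4-methoxybenzyl)-β-D-xylo-hex-5-enopyranoside, via dibenzyl iodide 16 (not isolated)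
Conditions: BnBr (3 equiv), then NaH (4 equiv), DMF, 0 °C to rt
Reagents that add atoms: benzyl bromide, BrCc1ccccc1
Why: Williamson benzylation of O2 and O4 followed in the same flask by E2 dehydroiodination of the primary iodide gives the exocyclic enol ether (the standard entry to 6-deoxyhex-5-enopyranosides), and having benzyl bromide present before NaH is added lets the 2-alkoxide be benzylated before it can displace the aglycon.

Step 12
Reactants: 17 6-bromo-4-oxo-2-(2-phenylethyl)-4H-chromen-7-yl 2,4-di-O-benzyl-6-deoxy-3-O-(4-methoxybenzyl)-β-D-xylo-hex-5-enopyranoside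
Product: 19 (2S,3R,4S,5R)-2,4-bis(benzyloxy)-5-{[6-bromo-4-oxo-2-(2-phenylethyl)-4H-chromen-7-yl]oxy}-3-[(4-methoxybenzyl)oxy]cyclohexan-1-one, via titanium enolate aryloxycarbenium zwitterion 18 (not isolated)
Conditions: TiCl3(OiPr) (3 equiv, from TiCl4 and Ti(OiPr)4, 3:1), CH2Cl2, −78 °C, short contact time; aq. NaHCO3
Reagents that add atoms: none
Why: TiCl3(OiPr) binds the ring oxygen of the enol ether and, with lone-pair assistance from the aglycon oxygen O7', the anomeric C–O(ring) bond heterolyses to zwitterion 18, a titanium enolate (C8a–O–Ti, nucleophilic carbon C4a) tethered to an aryloxycarbenium ion (C5=O+–Ar); attack of C4a on C5 within this ion pair forms the C4a–C5 bond and, after quench, ketone 19. The closest known reaction type is the Lewis-acid-promoted rearrangement of 6-deoxyhex-5-enopyranosides to cyclohexanones or cyclohexanols with the anomeric substituent retained, an intramolecular Mukaiyama-aldol-like variant of the Ferrier carbocyclization, applied here to an aryl glycoside. Ring A closes in a 6-(enolendo)-exo-trig mode, with both enolate carbons inside the new six-membered ring and the C=O+ bond outside it. The only new stereocentre, C5, is substrate-controlled: bond formation inside the contact ion pair through a chair transition state with the three ether substituents and the aryloxy group equatorial returns the aryl ether trans to O6, that is with net retention of the β configuration. The step needs endocyclic instead of exocyclic C–O cleavage, which is secured by the β-anomer (an aglycon-oxygen lone pair lies antiperiplanar to the ring C–O bond) and by the low basicity of the electron-poor, ortho-brominated chromonyl ether oxygen relative to the enol ether oxygen. An excess of reagent saturates the chromone carbonyl, and −78 °C with a short contact time should preserve the PMB ether and prevent dissociation of the ion pair or β-elimination of the aryloxide from 19.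

Step 13
Reactants: 19 (2S,3R,4S,5R)-2,4-bis(benzyloxy)-5-{[6-bromo-4-oxo-2-(2-phenylethyl)-4H-chromen-7-yl]oxy}-3-[(4-methoxybenzyl)oxy]cyclohexan-1-one
Product: 20 trimethylsilyl enol ether of 19 (C8a–OSiMe3, C8a=C4a double bond; the four ether-bearing stereocentres unchanged)
Conditions: Me3SiOTf, Et3N, CH2Cl2, −78 to 0 °C; non-aqueous work-up, used crude
Reagents that add atoms: trimethylsilyl trifluoromethanesulfonate, C[Si](C)(C)OS(=O)(=O)C(F)(F)F
Why: Soft enolisation (O-silylation of the ketone, then deprotonation by Et3N at the unhindered C4a methylene and not at the tertiary, ether-bearing C8–H) should give the less substituted silyl enol ether, and because no free enolate is formed β-elimination of the C5 aryloxide is avoided.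

Step 14
Reactants: 20 trimethylsilyl enol ether of 19; 6 6-[2-(4-methoxyphenyl)ethyl]-2,2-dimethyl-4H-1,3-dioxin-4-one
Product: 23 (5R,6S,7R,8S)-6,8-bis(benzyloxy)-5-{[6-bromo-4-oxo-2-(2-phenylethyl)-4H-chromen-7-yl]oxy}-7-[(4-methoxybenzyl)oxy]-2-[2-(4-methoxyphenyl)ethyl]-5,6,7,8-tetrahydro-4H-chromen-4-one, via acylketene 21 (not isolated), via silyloxy dihydropyranone cycloadduct 22 (not isolated)
Conditions: toluene, 110 °C; then TsOH·H2O (cat.), rt
Reagents that add atoms: none
Why: Thermal retro-[4+2] of dioxinone 6 releases acetone and acylketene 21, which undergoes a hetero-Diels–Alder reaction with the electron-rich enol ether (ketene carbon to C4a, acyl oxygen to C8a) to give 22, and acid-catalysed loss of Me3SiOH then delivers the γ-pyranone (the known acylketene–enol ether route to 4-pyranones).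

Step 15
Reactants: 23 (5R,6S,7R,8S)-6,8-bis(benzyloxy)-5-{[6-bromo-4-oxo-2-(2-phenylethyl)-4H-chromen-7-yl]oxy}-7-[(4-methoxybenzyl)oxy]-2-[2-(4-methoxyphenyl)ethyl]-5,6,7,8-tetrahydro-4H-chromen-4-one
Product: 24 the C7 alcohol: 6,8-bis(benzyloxy)-5-{[6-bromo-4-oxo-2-(2-phenylethyl)-4H-chromen-7-yl]oxy}-7-hydroxy-2-[2-(4-methoxyphenyl)ethyl]-5,6,7,8-tetrahydro-4H-chromen-4-one (spatial arrangement at C5–C8 as in 23)
Conditions: DDQ (1.3 equiv), CH2Cl2/pH 7 phosphate buffer, 0 °C
Reagents that add atoms: none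
Why: Oxidative PMB cleavage by DDQ (benzylic hydride abstraction, then hydrolysis of the oxocarbenium ion) frees O7, while the benzyl ethers and the 4-methoxyphenethyl group, which has no α-oxygen, are oxidised much more slowly.

Step 16
Reactants: 24 the C7 alcohol
Product: 25 6,8-di-O-benzyl ether of the target (bridged benzo-1,4-dioxepine with C5–O–C7' and C7–O–C6' links; spatial arrangement at C5–C8 as in 23)
Conditions: Pd(OAc)2 (10 mol %), 2-(di-tert-butylphosphino)-1,1'-binaphthyl (12 mol %), Cs2CO3, toluene, 80 °C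
Reagents that add atoms: none
Why: Buchwald–Hartwig-type intramolecular C–O coupling (oxidative addition of C6'–Br to zerovalent palladium, alkoxide binding, reductive elimination driven by the bulky electron-rich phosphine) closes the seven-membered dioxepine, which is geometrically possible because O5 and O7 are 1,3-cis and become diaxial on ring A, and no bond to a stereocentre is broken.

Step 17
Reactants: 25 6,8-di-O-benzyl ether of the target
Product: 26 (+)-4'-methoxyaquisinenone G
Conditions: BCl3 (6 equiv), pentamethylbenzene, CH2Cl2, −78 °C; MeOH quench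
Reagents that add atoms: none
Why: BCl3 cleaves the two benzyl ethers at −78 °C with pentamethylbenzene trapping the benzyl cations (Friedel–Crafts benzylation of the scavenger), conditions under which the aryl methyl ether, both pyranones and the two aryl alkyl ether bridges should persist.

Compound list

1 | 1-(5-bromo-2,4-dihydroxyphenyl)ethanone | CC(=O)c1cc(Br)c(O)cc1O | starting material
2 | ethyl 3-phenylpropanoate | CCOC(=O)CCc1ccccc1 | starting material
3 | 1-(5-bromo-2,4-dihydroxyphenyl)-5-phenylpentane-1,3-dione | O=C(CCc1ccccc1)CC(=O)c1cc(Br)c(O)cc1O | intermediate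
4 | 6-bromo-7-hydroxy-2-(2-phenylethyl)-4H-chromen-4-one | O=c1cc(CCc2ccccc2)oc2cc(O)c(Br)cc12 | intermediate
5 | 2,2,6-trimethyl-4H-1,3-dioxin-4-one | CC1=CC(=O)OC(C)(C)O1 | starting material
6 | 6-[2-(4-methoxyphenyl)ethyl]-2,2-dimethyl-4H-1,3-dioxin-4-one | COc1ccc(CCC2=CC(=O)OC(C)(C)O2)cc1 | intermediate
7 | 1,2:5,6-di-O-isopropylidene-α-D-glucofuranose | CC1(C)OC[C@@H](O1)[C@H]1O[C@@H]2OC(C)(C)O[C@@H]2[C@H]1O | starting material
8 | 1,2:5,6-di-O-isopropylidene-3-O-(4-methoxybenzyl)-α-D-glucofuranose | CC1(C)OC[C@@H](O1)[C@H]1O[C@@H]2OC(C)(C)O[C@@H]2[C@H]1OCc1ccc(OC)cc1 | intermediate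
9 | 3-O-(4-methoxybenzyl)-D-glucopyranose (anomeric mixture) | OC[C@H]1OC(O)[C@H](O)[C@@H](OCc2ccc(OC)cc2)[C@@H]1O | intermediate
10 | 1,2,4,6-tetra-O-acetyl-3-O-(4-methoxybenzyl)-D-glucopyranose (anomeric mixture) | CC(=O)OC[C@H]1OC(OC(C)=O)[C@H](OC(C)=O)[C@@H](OCc2ccc(OC)cc2)[C@@H]1OC(C)=O | intermediate
11 | 2,4,6-tri-O-acetyl-3-O-(4-methoxybenzyl)-D-glucopyranose (anomeric mixture) | CC(=O)OC[C@H]1OC(O)[C@H](OC(C)=O)[C@@H](OCc2ccc(OC)cc2)[C@@H]1OC(C)=O | intermediate
12 | 2,4,6-tri-O-acetyl-3-O-(4-methoxybenzyl)-D-glucopyranosyl N-phenyl-2,2,2-trifluoroacetimidate (anomeric mixture) | CC(=O)OC[C@H]1OC(OC(=Nc2ccccc2)C(F)(F)F)[C@H](OC(C)=O)[C@@H](OCc2ccc(OC)cc2)[C@@H]1OC(C)=O | intermediate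
13 | 6-bromo-4-oxo-2-(2-phenylethyl)-4H-chromen-7-yl 2,4,6-tri-O-acetyl-3-O-(4-methoxybenzyl)-β-D-glucopyranoside | CC(=O)OC[C@H]1O[C@@H](Oc2cc3oc(CCc4ccccc4)cc(=O)c3cc2Br)[C@H](OC(C)=O)[C@@H](OCc2ccc(OC)cc2)[C@@H]1OC(C)=O | intermediate
14 | 6-bromo-4-oxo-2-(2-phenylethyl)-4H-chromen-7-yl 3-O-(4-methoxybenzyl)-β-D-glucopyranoside | OC[C@H]1O[C@@H](Oc2cc3oc(CCc4ccccc4)cc(=O)c3cc2Br)[C@H](O)[C@@H](OCc2ccc(OC)cc2)[C@@H]1O | intermediate
15 | 6-bromo-4-oxo-2-(2-phenylethyl)-4H-chromen-7-yl 6-deoxy-6-iodo-3-O-(4-methoxybenzyl)-β-D-glucopyranoside | IC[C@H]1O[C@@H](Oc2cc3oc(CCc4ccccc4)cc(=O)c3cc2Br)[C@H](O)[C@@H](OCc2ccc(OC)cc2)[C@@H]1O | intermediate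
16 | 6-bromo-4-oxo-2-(2-phenylethyl)-4H-chromen-7-yl 2,4-di-O-benzyl-6-deoxy-6-iodo-3-O-(4-methoxybenzyl)-β-D-glucopyranoside | IC[C@H]1O[C@@H](Oc2cc3oc(CCc4ccccc4)cc(=O)c3cc2Br)[C@H](OCc2ccccc2)[C@@H](OCc2ccc(OC)cc2)[C@@H]1OCc1ccccc1 | intermediate
17 | 6-bromo-4-oxo-2-(2-phenylethyl)-4H-chromen-7-yl 2,4-di-O-benzyl-6-deoxy-3-O-(4-methoxybenzyl)-β-D-xylo-hex-5-enopyranoside | C=C1[C@@H](OCc2ccccc2)[C@H](OCc2ccc(OC)cc2)[C@@H](OCc2ccccc2)[C@H](Oc2cc3oc(CCc4ccccc4)cc(=O)c3cc2Br)O1 | intermediate
18 | ring-opened zwitterion of 17: trichloro(isopropoxy)titanate enolate across C8a/C4a, aryloxycarbenium ion at C5 | C=C(O[Ti-](Cl)(Cl)(Cl)OC(C)C)[C@@H](OCc1ccccc1)[C@H](OCc1ccc(OC)cc1)[C@@H](OCc1ccccc1)C=[O+]c1cc2oc(CCc3ccccc3)cc(=O)c2cc1Br | intermediate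
19 | (2S,3R,4S,5R)-2,4-bis(benzyloxy)-5-{[6-bromo-4-oxo-2-(2-phenylethyl)-4H-chromen-7-yl]oxy}-3-[(4-methoxybenzyl)oxy]cyclohexan-1-one | O=C1[C@@H](OCc2ccccc2)[C@H](OCc2ccc(OC)cc2)[C@@H](OCc2ccccc2)[C@H](Oc2cc3oc(CCc4ccccc4)cc(=O)c3cc2Br)C1 | intermediate
20 | trimethylsilyl enol ether of 19 (C8a–OSiMe3, C8a=C4a) | C[Si](C)(C)OC1=C[C@@H](Oc2cc3oc(CCc4ccccc4)cc(=O)c3cc2Br)[C@H](OCc2ccccc2)[C@@H](OCc2ccc(OC)cc2)[C@@H]1OCc1ccccc1 | intermediate
21 | 5-(4-methoxyphenyl)-3-oxopent-1-en-1-one (acylketene) | COc1ccc(CCC(=O)C=C=O)cc1 | intermediate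
22 | 8a-(trimethylsilyloxy)-4a,5,6,7,8,8a-hexahydro-4H-chromen-4-one cycloadduct carrying the substituents of 23 (C4a and C8a unassigned) | COc1ccc(CCC2=CC(=O)C3[C@@H](Oc4cc5oc(CCc6ccccc6)cc(=O)c5cc4Br)[C@H](OCc4ccccc4)[C@@H](OCc4ccc(OC)cc4)[C@H](OCc4ccccc4)C3(O[Si](C)(C)C)O2)cc1 | intermediate
23 | (5R,6S,7R,8S)-6,8-bis(benzyloxy)-5-{[6-bromo-4-oxo-2-(2-phenylethyl)-4H-chromen-7-yl]oxy}-7-[(4-methoxybenzyl)oxy]-2-[2-(4-methoxyphenyl)ethyl]-5,6,7,8-tetrahydro-4H-chromen-4-one | COc1ccc(CCc2cc(=O)c3c(o2)[C@@H](OCc2ccccc2)[C@H](OCc2ccc(OC)cc2)[C@@H](OCc2ccccc2)[C@@H]3Oc2cc3oc(CCc4ccccc4)cc(=O)c3cc2Br)cc1 | intermediate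
24 | 6,8-bis(benzyloxy)-5-{[6-bromo-4-oxo-2-(2-phenylethyl)-4H-chromen-7-yl]oxy}-7-hydroxy-2-[2-(4-methoxyphenyl)ethyl]-5,6,7,8-tetrahydro-4H-chromen-4-one (arrangement at C5–C8 as in 23) | COc1ccc(CCc2cc(=O)c3c(o2)[C@@H](OCc2ccccc2)[C@H](O)[C@@H](OCc2ccccc2)[C@@H]3Oc2cc3oc(CCc4ccccc4)cc(=O)c3cc2Br)cc1 | intermediate
25 | 6,8-di-O-benzyl-(+)-4'-methoxyaquisinenone G (bridged dioxepine, C5–O–C7' and C7–O–C6') | COc1ccc(CCc2cc(=O)c3c(o2)[C@@H](OCc2ccccc2)[C@@H]2Oc4cc5c(=O)cc(CCc6ccccc6)oc5cc4O[C@H]3[C@@H]2OCc2ccccc2)cc1 | intermediate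
26 | (+)-4'-methoxyaquisinenone G | COc1ccc(CCc2cc(=O)c3c(o2)[C@@H](O)[C@@H]2Oc4cc5c(=O)cc(CCc6ccccc6)oc5cc4O[C@H]3[C@@H]2O)cc1 | target

Total step count: 17. Longest linear sequence: 15 steps (7 to 26, steps 3 to 17); steps 1 and 2 supply the two side fragments.

Steps most likely to fail

Step 12. The rearrangement could be diverted by exocyclic heterolysis that expels the chromonyl oxide, by Lewis-acid loss of the PMB ether, by capture of the reagent at the chromone carbonyl, or by β-elimination of the aryloxide from the product. The fallback separates ring closure from ether formation and sets out from 17. Catalytic Hg(OCOCF3)2 in acetone/water (the aglycon-releasing Ferrier carbocyclization: oxymercuration of the enol ether, loss of phenol 4, which is recovered, and intramolecular aldol closure) should give (2S,3R,4S,5S)-2,4-bis(benzyloxy)-5-hydroxy-3-[(4-methoxybenzyl)oxy]cyclohexan-1-one F1. Its hydroxyl is expected axial, trans to the PMB-bearing oxygen, as is usual for gluco-configured substrates. Mitsunobu etherification of F1 with phenol 4 (PPh3, DIAD, toluene, 0 °C) then inverts that carbinol and rejoins the route at 19. The acidity of 4 keeps the phenoxide weakly basic, which should limit dehydration of the β-hydroxy ketone.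

Step 16. The cyclisation could fail through β-hydride elimination from the palladium alkoxide (oxidation at C7 with reduction of the C6'–Br bond), through slow reductive elimination for the bridged seven-membered ring, or through carbonate-induced elimination across C7–C8. The fallback replaces the hot, basic palladium coupling by a room-temperature oxidative copper coupling and sets out from 23. Miyaura borylation (Pd(dppf)Cl2, B2pin2, KOAc, 1,4-dioxane, 90 °C) should give the C6' pinacol boronate of 23 F2. DDQ removal of the PMB group as in step 15 then gives the C7 alcohol boronate F3. Chan–Lam etherification (Cu(OAc)2, pyridine, 4 Å MS, air, CH2Cl2, rt) closes the C7–O–C6' bond and rejoins the route at 25.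

Step 14. The annulation could suffer from thermal ionisation or elimination of the allylic C5 aryloxy group of the silyl enol ether at 110 °C, from dimerisation of the acylketene outrunning cycloaddition to a hindered trisubstituted enol ether, or from premature desilylation. The fallback builds the pyranone stepwise at low temperature and sets out from 20. Mukaiyama aldol addition (BF3·OEt2, CH2Cl2, −78 °C) to 5-(4-methoxyphenyl)pent-2-ynal F4, itself made from commercial 1-(but-3-yn-1-yl)-4-methoxybenzene by n-BuLi then DMF, should give the C4a aldol adduct (diastereomer mixture) F5. Dess–Martin oxidation gives the 2-alkynoyl ketone F6. Its enol should cyclise onto the ynone in 6-endo-dig fashion (Ph3PAuCl/AgOTf, cat., CH2Cl2, rt) and rejoin the route at 23.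

Further compounds

F1 | step 12 | (2S,3R,4S,5S)-2,4-bis(benzyloxy)-5-hydroxy-3-[(4-methoxybenzyl)oxy]cyclohexan-1-one | O=C1[C@@H](OCc2ccccc2)[C@H](OCc2ccc(OC)cc2)[C@@H](OCc2ccccc2)[C@@H](O)C1
F2 | step 16 | C6' pinacol boronate of 23 (4,4,5,5-tetramethyl-1,3,2-dioxaborolan-2-yl in place of Br) | COc1ccc(CCc2cc(=O)c3c(o2)[C@@H](OCc2ccccc2)[C@H](OCc2ccc(OC)cc2)[C@@H](OCc2ccccc2)[C@@H]3Oc2cc3oc(CCc4ccccc4)cc(=O)c3cc2B2OC(C)(C)C(C)(C)O2)cc1
F3 | step 16 | C7 alcohol of the C6' pinacol boronate | COc1ccc(CCc2cc(=O)c3c(o2)[C@@H](OCc2ccccc2)[C@H](O)[C@@H](OCc2ccccc2)[C@@H]3Oc2cc3oc(CCc4ccccc4)cc(=O)c3cc2B2OC(C)(C)C(C)(C)O2)cc1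
F4 | step 14 | 5-(4-methoxyphenyl)pent-2-ynal | COc1ccc(CCC#CC=O)cc1
F5 | step 14 | 2,4-bis(benzyloxy)-5-{[6-bromo-4-oxo-2-(2-phenylethyl)-4H-chromen-7-yl]oxy}-6-[1-hydroxy-5-(4-methoxyphenyl)pent-2-yn-1-yl]-3-[(4-methoxybenzyl)oxy]cyclohexan-1-one (mixture at C6 and the carbinol) | COc1ccc(CCC#CC(O)C2C(=O)[C@@H](OCc3ccccc3)[C@H](OCc3ccc(OC)cc3)[C@@H](OCc3ccccc3)[C@@H]2Oc2cc3oc(CCc4ccccc4)cc(=O)c3cc2Br)cc1
F6 | step 14 | 2,4-bis(benzyloxy)-5-{[6-bromo-4-oxo-2-(2-phenylethyl)-4H-chromen-7-yl]oxy}-3-[(4-methoxybenzyl)oxy]-6-[5-(4-methoxyphenyl)pent-2-ynoyl]cyclohexan-1-one | COc1ccc(CCC#CC(=O)C2C(=O)[C@@H](OCc3ccccc3)[C@H](OCc3ccc(OC)cc3)[C@@H](OCc3ccccc3)[C@@H]2Oc2cc3oc(CCc4ccccc4)cc(=O)c3cc2Br)cc1
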